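**Retrosynthetic overview**

1. The target is opened to benzyl quinate plus three tri-O-benzylgalloyl chlorides; one hydrogenolysis at the end frees nine phenols and the acid, and the hindered tertiary 1-OH is never acylated.
2. Benzyl quinate comes from 3,4-O-isopropylidene-1,5-quinide, the γ-lactone (6-oxabicyclo[3.2.1]octan-7-one) in which the carboxyl carbon on C1 is tied to O-5.
3. The quinide comes from ring contraction of a cycloheptane-1,2-dione held as its transannular five-membered hemiketal (8-oxabicyclo[3.2.1]octane): a tethered benzilic ester 1,2-shift makes the cyclohexane, the quaternary C1(OH)(CO–O) and its configuration together. Enabling feature: C1 of the target is a tertiary α-hydroxy-acid carbon whose carboxyl is 1,3-cis to O-5 on the cyclohexane, while O-3/O-4 are cis and can be locked as an acetonide, so only O-5 can bridge.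
4. The dione comes from a cycloheptene (dihydroxylation, oxidation), made by RCM of a nona-1,8-diene from 2-deoxy-L-ribose (sugar C3/C4 become quinic C3/C4; quinic C5 by reagent-controlled allylation).
5. Ring order: dioxolane, cycloheptene, oxolane hemiketal, then cyclohexane/γ-lactone by contraction; lactone and dioxolane are opened before acylation.

Key step: step 10

**Remarks**

- The target is read as the 3,4,5-tri-O-galloyl ester of (−)-quinic acid (O-3/O-4 cis, O-5 trans to O-4, carboxyl cis to O-5); quinic numbering is used for six-membered compounds.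
- Seven-membered intermediates are numbered C1–C7: C1/C2 are the alkene or carbonyl carbons (C1 next to C7), C3 and C7 the CH2 groups, C4/C5 the acetonide carbons, C6 the carbinol carbon. C4, C5, C6 become quinic C3, C4, C5; C1 becomes quinic C1; C2 becomes the carboxyl carbon.
- 2-Deoxy-L-ribose, (+)-Ipc2B(allyl) solution and 3,4,5-tris(benzyloxy)benzoyl chloride are taken as purchased.
- The face of dihydroxylation in step 7 is immaterial (both centres are oxidised in step 8); 8 is drawn as the cis-diol anti to the dioxolane.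

**Route**

Step 1
Reactants: 1 2-deoxy-L-ribose
Product: 2 3,4-O-isopropylidene-2-deoxy-L-ribopyranose
Conditions: 2-methoxypropene, PPTS (cat.), EtOAc, 0 °C to rt
Reagents that add atoms: 2-methoxypropene, C=C(C)OC
Why: Kinetic acetalisation of the cis-3,4-diol of the pyranose (acetonide protection) should give the cis-fused dioxolane and leave the lactol free; no stereocentre is made.

Step 2
Reactants: 2 3,4-O-isopropylidene-2-deoxy-L-ribopyranose
Product: 3 [(4S,5R)-2,2-dimethyl-5-(prop-2-en-1-yl)-1,3-dioxolan-4-yl]methanol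
Conditions: Ph3PCH3Br, KOtBu, THF, 0 °C to rt
Reagents that add atoms: methyltriphenylphosphonium bromide, C[P+](c1ccccc1)(c1ccccc1)c1ccccc1.[Br-]
Why: The lactol is in equilibrium with the hydroxy aldehyde, which the non-stabilised ylide traps (Wittig methylenation), releasing only the primary hydroxyl because the secondary ones are in the acetonide.

Step 3
Reactants: 3 [(4S,5R)-2,2-dimethyl-5-(prop-2-en-1-yl)-1,3-dioxolan-4-yl]methanol
Product: 4 (4R,5R)-2,2-dimethyl-5-(prop-2-en-1-yl)-1,3-dioxolane-4-carbaldehyde
Conditions: DMP, pyridine, CH2Cl2, 0 °C to rt; used crude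
Reagents that add atoms: none
Why: Buffered Dess–Martin oxidation should give the aldehyde without a base strong enough to epimerise the cis α-alkoxy centre.

Step 4
Reactants: 4 (4R,5R)-2,2-dimethyl-5-(prop-2-en-1-yl)-1,3-dioxolane-4-carbaldehyde
Product: 5 (1R)-1-[(4S,5R)-2,2-dimethyl-5-(prop-2-en-1-yl)-1,3-dioxolan-4-yl]but-3-en-1-ol
Conditions: (+)-Ipc2B(allyl) (from (−)-α-pinene), Et2O, −78 °C; then NaOH, H2O2, 0 °C to rt
Reagents that add atoms: (+)-B-allyldiisopinocampheylborane, C=CCB([C@H]1C[C@H]2C[C@@H]([C@@H]1C)C2(C)C)[C@H]1C[C@H]2C[C@@H]([C@@H]1C)C2(C)C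
Why: Brown allylation through a chair Zimmerman–Traxler transition state, in which the (+)-reagent should deliver allyl to the Re face and set the new carbinol centre R (threo to the neighbouring dioxolane oxygen) by reagent control against the modest Felkin bias of the aldehyde.

Step 5
Reactants: 5 (1R)-1-[(4S,5R)-2,2-dimethyl-5-(prop-2-en-1-yl)-1,3-dioxolan-4-yl]but-3-en-1-ol
Product: 6 tert-butyl{[(1R)-1-[(4R,5R)-2,2-dimethyl-5-(prop-2-en-1-yl)-1,3-dioxolan-4-yl]but-3-en-1-yl]oxy}dimethylsilane
Conditions: TBSOTf, 2,6-lutidine, CH2Cl2, −78 to 0 °C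
Reagents that add atoms: tert-butyldimethylsilyl triflate, CC(C)(C)[Si](C)(C)OS(=O)(=O)C(F)(F)F
Why: Silyl triflate silylation of the hindered secondary alcohol masks the future tether oxygen through the two oxidations.

Step 6
Reactants: 6 tert-butyl{[(1R)-1-[(4R,5R)-2,2-dimethyl-5-(prop-2-en-1-yl)-1,3-dioxolan-4-yl]but-3-en-1-yl]oxy}dimethylsilane
Product: 7 (4R,5R,6R)-6-(tert-butyldimethylsilyloxy)-4,5-(isopropylidenedioxy)cyclohept-1-ene
Conditions: Grubbs II (cat.), CH2Cl2 (dilute), 40 °C
Reagents that add atoms: none
Why: Ring-closing metathesis of the 1,8-diene, pre-organised by the cis-dioxolane, should close the seven-membered ring with loss of ethylene and without touching a stereocentre.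

Step 7
Reactants: 7 (4R,5R,6R)-6-(tert-butyldimethylsilyloxy)-4,5-(isopropylidenedioxy)cyclohept-1-ene
Product: 8 (1S,2R,4R,5R,6R)-6-(tert-butyldimethylsilyloxy)-4,5-(isopropylidenedioxy)cycloheptane-1,2-diol
Conditions: OsO4 (cat.), NMO, acetone/H2O, rt
Reagents that add atoms: N-methylmorpholine N-oxide, C[N+]1([O-])CCOCC1; water, O
Why: Upjohn syn-dihydroxylation of the cis-disubstituted alkene should give the cis-diol, mainly anti to the dioxolane, and either facial isomer serves because both new centres become carbonyls.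

Step 8
Reactants: 8 (1S,2R,4R,5R,6R)-6-(tert-butyldimethylsilyloxy)-4,5-(isopropylidenedioxy)cycloheptane-1,2-diol
Product: 9 (4R,5R,6R)-6-(tert-butyldimethylsilyloxy)-4,5-(isopropylidenedioxy)cycloheptane-1,2-dione
Conditions: IBX, DMSO, rt to 40 °C
Reagents that add atoms: none
Why: IBX oxidises both carbinols of a 1,2-diol to the 1,2-diketone without glycol cleavage and without base, which should avoid β-elimination of the C4 and C6 oxygens.

Step 9
Reactants: 9 (4R,5R,6R)-6-(tert-butyldimethylsilyloxy)-4,5-(isopropylidenedioxy)cycloheptane-1,2-dione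
Product: 11 1-hydroxy-3,4-(isopropylidenedioxy)-8-oxabicyclo[3.2.1]octan-7-one (transannular hemiketal; acetonide on the face opposite the oxygen bridge), via hydroxy dione 10 (not isolated)
Conditions: HF·pyridine, pyridine, THF, 0 °C to rt
Reagents that add atoms: none
Why: Buffered fluoride desilylation frees the C6 hydroxyl, which should add across the ring to the electrophilic C2 carbonyl (5-exo-trig) to give the five-membered hemiketal, whose new centre at C2 is fixed by the bridge on the face of the C6 oxygen.

Step 10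
Reactants: 11 1-hydroxy-3,4-(isopropylidenedioxy)-8-oxabicyclo[3.2.1]octan-7-one
Product: 14 3,4-O-isopropylidenequinic acid 1,5-lactone (quinide acetonide), via lithium hemiketalate 12 (not isolated), via lithium lactone alkoxide 13 (not isolated)
Conditions: LiHMDS (1.05 equiv), THF, −78 °C to rt; AcOH
Reagents that add atoms: none
Why: Proposed new method: LiHMDS should remove only the hemiketal proton, and in the lithium chelate between the C2 alkoxide and the C1 ketone the C2–C3 bond stands nearly perpendicular to the C1=O plane, so C3 shifts from C2 to C1 while C2 collapses to the lactone carbonyl, driven by the gain of an ester from a ketone plus hemiketal. The closest known reactions are the benzilic ester rearrangement of 1,2-diketones with alkoxides and the hydroxide-induced contraction of cycloheptane-1,2-dione to 1-hydroxycyclohexanecarboxylic acid; what is new is that the alkoxide is a transannular hydroxyl of the substrate, held as a hemiketal. The cyclohexane (C1, C3–C7) is closed by this anionic 1,2-alkyl shift, a contraction of the seven-membered carbocycle that expels C2 as the exocyclic carboxyl carbon, and the γ-lactone is the oxolane already closed in step 9, changing only from hemiketal to ester. The one new stereocentre, quaternary C1, is controlled by the tether: C2 stays bonded to the bridging oxygen and so to C6, which forces the carboxyl carbon onto the face of O-5 (quinic numbering) and the new hydroxyl onto the other. The step needs the shift to outrun retro-aldol opening, enolisation and β-elimination toward a tropolone; this is secured because C2 is sp3 in the resting hemiketal (no acidic C3–H beside the acetonide oxygen), because only the C6 oxygen can reach a carbonyl through a five-membered ring while O-4 and O-5 are locked in the acetonide, and because one equivalent of a non-nucleophilic base is used cold.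

Step 11
Reactants: 14 3,4-O-isopropylidenequinic acid 1,5-lactone
Product: 16 benzyl 3,4-O-isopropylidenequinate, via potassium carboxylate 15 (not isolated)
Conditions: KOH (1.05 equiv), THF/H2O, 0 °C to rt; evaporate; BnBr, DMF, rt
Reagents that add atoms: potassium hydroxide, [K+].[OH-]; benzyl bromide, BrCc1ccccc1
Why: Saponification opens the γ-lactone and the carboxylate is O-alkylated by benzyl bromide (SN2 esterification), while the free hydroxyls are not alkylated without a stronger base.

Step 12
Reactants: 16 benzyl 3,4-O-isopropylidenequinate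
Product: 17 benzyl (−)-quinate
Conditions: AcOH/H2O (4:1), 40 °C
Reagents that add atoms: none
Why: Mild acid hydrolysis of the dioxolane (acetal cleavage) should free the cis-3,4-diol while the benzyl ester survives.

Step 13
Reactants: 17 benzyl (−)-quinate; 18 3,4,5-tris(benzyloxy)benzoyl chloride
Product: 19 benzyl 3,4,5-tris-O-[3,4,5-tris(benzyloxy)benzoyl]quinate
Conditions: 18 (4 equiv), DMAP, pyridine/CH2Cl2, 0 °C to rt
Reagents that add atoms: 3,4,5-tris(benzyloxy)benzoyl chloride (18), O=C(Cl)c1cc(OCc2ccccc2)c(OCc2ccccc2)c(OCc2ccccc2)c1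
Why: DMAP-catalysed acylation with the acid chloride should esterify the three secondary hydroxyls, whereas the tertiary α-carboalkoxy 1-OH is too hindered to react under these conditions.

Step 14
Reactants: 19 benzyl 3,4,5-tris-O-[3,4,5-tris(benzyloxy)benzoyl]quinate
Product: 20 3,4,5-tri-O-galloylquinic acid (CNP0148451.1)
Conditions: H2 (1 atm), Pd/C, THF/MeOH, rt
Reagents that add atoms: none
Why: Catalytic hydrogenolysis cleaves the nine aryl benzyl ethers and the benzyl ester in one neutral operation that leaves the three aryl esters and all stereocentres intact.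

**Compound list**

1 | 2-deoxy-L-ribose (pyranose form) | OC1C[C@@H](O)[C@@H](O)CO1 | starting material
2 | 3,4-O-isopropylidene-2-deoxy-L-ribopyranose | OC1C[C@H]2OC(C)(C)O[C@H]2CO1 | intermediate
3 | [(4S,5R)-2,2-dimethyl-5-(prop-2-en-1-yl)-1,3-dioxolan-4-yl]methanol | C=CC[C@H]1OC(C)(C)O[C@H]1CO | intermediate
4 | (4R,5R)-2,2-dimethyl-5-(prop-2-en-1-yl)-1,3-dioxolane-4-carbaldehyde | C=CC[C@H]1OC(C)(C)O[C@H]1C=O | intermediate
5 | (1R)-1-[(4S,5R)-2,2-dimethyl-5-(prop-2-en-1-yl)-1,3-dioxolan-4-yl]but-3-en-1-ol | C=CC[C@H]1OC(C)(C)O[C@H]1[C@H](O)CC=C | intermediate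
6 | TBS ether of 5 | C=CC[C@H]1OC(C)(C)O[C@H]1[C@H](O[Si](C)(C)C(C)(C)C)CC=C | intermediate
7 | (4R,5R,6R)-6-(tert-butyldimethylsilyloxy)-4,5-(isopropylidenedioxy)cyclohept-1-ene | C1=CC[C@H]2OC(C)(C)O[C@H]2[C@H](O[Si](C)(C)C(C)(C)C)C1 | intermediate
8 | (1S,2R,4R,5R,6R)-6-(tert-butyldimethylsilyloxy)-4,5-(isopropylidenedioxy)cycloheptane-1,2-diol | O[C@@H]1[C@H](O)C[C@H]2OC(C)(C)O[C@H]2[C@H](O[Si](C)(C)C(C)(C)C)C1 | intermediate
9 | (4R,5R,6R)-6-(tert-butyldimethylsilyloxy)-4,5-(isopropylidenedioxy)cycloheptane-1,2-dione | O=C1C(=O)C[C@H]2OC(C)(C)O[C@H]2[C@H](O[Si](C)(C)C(C)(C)C)C1 | intermediate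
10 | (4R,5S,6R)-6-hydroxy-4,5-(isopropylidenedioxy)cycloheptane-1,2-dione | O=C1C(=O)C[C@H]2OC(C)(C)O[C@H]2[C@H](O)C1 | intermediate (not isolated)
11 | 1-hydroxy-3,4-(isopropylidenedioxy)-8-oxabicyclo[3.2.1]octan-7-one (C6-O to C2 hemiketal of 10) | O=C1C[C@H]2O[C@]1(O)C[C@H]3OC(C)(C)O[C@@H]23 | intermediate
12 | lithium alkoxide of hemiketal 11 | O=C1C[C@H]2O[C@]1([O-])C[C@H]3OC(C)(C)O[C@@H]23.[Li+] | intermediate (not isolated)
13 | lithium 1-alkoxide of quinide acetonide | O=C1O[C@@H]2C[C@@]1([O-])C[C@H]3OC(C)(C)O[C@@H]23.[Li+] | intermediate (not isolated)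
14 | 3,4-O-isopropylidenequinic acid 1,5-lactone | O=C1O[C@@H]2C[C@@]1(O)C[C@H]3OC(C)(C)O[C@@H]23 | intermediate
15 | potassium 3,4-O-isopropylidenequinate | O[C@@H]1C[C@](O)(C(=O)[O-])C[C@H]2OC(C)(C)O[C@@H]12.[K+] | intermediate (not isolated)
16 | benzyl 3,4-O-isopropylidenequinate | O[C@@H]1C[C@](O)(C(=O)OCc2ccccc2)C[C@H]2OC(C)(C)O[C@@H]12 | intermediate
17 | benzyl (−)-quinate | O[C@@H]1C[C@](O)(C(=O)OCc2ccccc2)C[C@@H](O)[C@H]1O | intermediate
18 | 3,4,5-tris(benzyloxy)benzoyl chloride | O=C(Cl)c1cc(OCc2ccccc2)c(OCc2ccccc2)c(OCc2ccccc2)c1 | starting material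
19 | benzyl 3,4,5-tris-O-[3,4,5-tris(benzyloxy)benzoyl]quinate | O=C(O[C@@H]1C[C@](O)(C(=O)OCc2ccccc2)C[C@@H](OC(=O)c2cc(OCc3ccccc3)c(OCc3ccccc3)c(OCc3ccccc3)c2)[C@H]1OC(=O)c1cc(OCc2ccccc2)c(OCc2ccccc2)c(OCc2ccccc2)c1)c1cc(OCc2ccccc2)c(OCc2ccccc2)c(OCc2ccccc2)c1 | intermediate
20 | 3,4,5-tri-O-galloylquinic acid | O=C(O[C@@H]1C[C@](O)(C(=O)O)C[C@@H](OC(=O)c2cc(O)c(O)c(O)c2)[C@H]1OC(=O)c1cc(O)c(O)c(O)c1)c1cc(O)c(O)c(O)c1 | target

**Step count**

Total steps: 14. Longest linear sequence: 14 (1 to 20).

**Steps most likely to fail**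

1. Step 10 (proposed new method). The lithium hemiketalate may reopen to the β-alkoxide of the dione and fragment by retro-aldol cleavage of C6–C7, or enolise and lose the C4/C6 oxygens toward a tropolone, faster than C3 migrates. The fallback sets out from dione 9 and runs the contraction in the classical untethered way. Aqueous Ba(OH)2 in dioxane (benzilic acid rearrangement, as for cycloheptane-1,2-dione itself) should give 5-O-(tert-butyldimethylsilyl)-3,4-O-isopropylidenequinic acid F1 together with its 1-epimer F2. TBAF in THF then frees O-5 to give 3,4-O-isopropylidenequinic acid F3 and its 1-epimer F4. DCC in CH2Cl2 lactonises only F3, whose carboxyl is cis to O-5; F4 cannot close and is removed by bicarbonate extraction. The route is rejoined at 14.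

2. Step 8. The iodine(V) reagent may cleave the glycol C–C bond, or the new dione may enolise and β-eliminate the silyloxy or dioxolane oxygen during work-up. The fallback sets out from alkene 7 and avoids the diol. Ru-catalysed ketohydroxylation (RuCl3 cat., Oxone, NaHCO3, EtOAc/MeCN/H2O) should give the silyloxy acyloin F5 as a regio- and stereoisomeric mixture, all of which converge. The single remaining carbinol is then oxidised with Dess–Martin periodinane, and the route is rejoined at 9.

3. Step 4. Facial selectivity may be poor in this mismatched double stereodifferentiation, and the cis-aldehyde may epimerise before addition. The fallback sets out from aldehyde 4 and uses substrate control followed by inversion. Allylboronic acid pinacol ester (CH2Cl2, rt) should add in the Felkin sense to give the erythro (1S)-alcohol F6. Mitsunobu inversion (4-nitrobenzoic acid, PPh3, DIAD, THF) gives the (1R)-4-nitrobenzoate F7, and K2CO3/MeOH releases 5, where the route is rejoined.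

**Further compounds**

F1 | step 10 | 5-O-(tert-butyldimethylsilyl)-3,4-O-isopropylidenequinic acid | CC(C)(C)[Si](C)(C)O[C@@H]1C[C@](O)(C(=O)O)C[C@H]2OC(C)(C)O[C@@H]12
F2 | step 10 | 5-O-(tert-butyldimethylsilyl)-3,4-O-isopropylidene-1-epi-quinic acid | CC(C)(C)[Si](C)(C)O[C@@H]1C[C@@](O)(C(=O)O)C[C@H]2OC(C)(C)O[C@@H]12
F3 | step 10 | 3,4-O-isopropylidenequinic acid | O[C@@H]1C[C@](O)(C(=O)O)C[C@H]2OC(C)(C)O[C@@H]12
F4 | step 10 | 3,4-O-isopropylidene-1-epi-quinic acid | O[C@@H]1C[C@@](O)(C(=O)O)C[C@H]2OC(C)(C)O[C@@H]12
F5 | step 8 | (4R,5R,6R)-6-(tert-butyldimethylsilyloxy)-1-hydroxy-4,5-(isopropylidenedioxy)cycloheptan-2-one (one regioisomer drawn, carbinol centre mixed) | OC1C(=O)C[C@H]2OC(C)(C)O[C@H]2[C@H](O[Si](C)(C)C(C)(C)C)C1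
F6 | step 4 | (1S)-1-[(4S,5R)-2,2-dimethyl-5-(prop-2-en-1-yl)-1,3-dioxolan-4-yl]but-3-en-1-ol | C=CC[C@H]1OC(C)(C)O[C@H]1[C@@H](O)CC=C
F7 | step 4 | 4-nitrobenzoate of alcohol 5 | C=CC[C@H]1OC(C)(C)O[C@H]1[C@H](OC(=O)c2ccc(cc2)[N+](=O)[O-])CC=C
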